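## Retrosynthetic overview

- The target is 3,5-dibromo-2-(2,4-dibromophenoxy)-4-methoxyphenol. The strategy rests on the 2,4-dibromophenyl ring: going round from the ether carbon C1' it carries Br (C2'), H (C3'), Br (C4'), H (C5'), the same sequence as C3–C6 of 3,5-dibromo-2-pyrone. C1'–O and C6'–H can therefore come from an aryl ethynyl ether.
- Endgame, read backwards: MOM removal ⇐ O-methylation ⇐ ortho,ortho-dibromination of a free phenol ⇐ desilylation of the cycloadduct.
- Key disconnection: the dibromophenyl ring ⇒ 3,5-dibromo-2-pyrone plus the ethynyl ether of the oxygenated ring, by [4+2] addition and retro-[4+2] loss of CO2.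
- Ynol ether ⇐ 1,2-dichlorovinyl ether ⇐ phenol, made from 2,5-dihydroxybenzaldehyde by silylation, MOM protection and Dakin oxidation; pyrone ⇐ coumalic acid.
- Ring order: the oxygenated ring is bought; the dibromophenyl ring is built de novo, already attached to the ether oxygen.

Key step: step 7

Remark: the target has no stereocentre, so "single enantiomer" has no bearing and the only selectivity to secure is regiochemical. A triisopropylsilyl ether is used on the oxygen that becomes OMe because it must survive carbonate in hot DMF and butyllithium.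

## Route

Step 1
Reactants: 1 coumalic acid
Product: 3 3,5-dibromo-2H-pyran-2-one, via 5-bromo-2H-pyran-2-one 2 (not isolated)
Conditions: NBS (2.5 equiv), LiOAc, MeCN–H2O, rt
Reagents that add atoms: N-bromosuccinimide, O=C1CCC(=O)N1Br
Why: Hunsdiecker-type bromodecarboxylation by ipso attack at C5 (the enol-ether β-carbon) followed by electrophilic bromination at C3, the other nucleophilic position of the pyrone; this is an established preparation of this pyrone.

Step 2
Reactants: 4 2,5-dihydroxybenzaldehyde
Product: 5 2-hydroxy-5-{[tri(propan-2-yl)silyl]oxy}benzaldehyde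
Conditions: TIPSCl (1.05 equiv), imidazole, DMF, 0 °C → rt
Reagents that add atoms: chlorotri(propan-2-yl)silane, CC(C)[Si](Cl)(C(C)C)C(C)C
Why: Chemoselective O-silylation; the 2-OH is held in a hydrogen bond to the formyl group and is more hindered, so the bulky silyl chloride should take the 5-OH.

Step 3
Reactants: 5 2-hydroxy-5-{[tri(propan-2-yl)silyl]oxy}benzaldehyde
Product: 6 2-(methoxymethoxy)-5-{[tri(propan-2-yl)silyl]oxy}benzaldehyde
Conditions: MOMCl, iPr2NEt, CH2Cl2, 0 °C → rt
Reagents that add atoms: chloromethyl methyl ether, COCCl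
Why: Williamson-type O-alkylation of the remaining phenol by the reactive α-chloro ether; the silyl ether and the aldehyde are inert to amine base.

Step 4
Reactants: 6 2-(methoxymethoxy)-5-{[tri(propan-2-yl)silyl]oxy}benzaldehyde
Product: 8 2-(methoxymethoxy)-5-{[tri(propan-2-yl)silyl]oxy}phenol, via aryl formate 7 (not isolated)
Conditions: mCPBA, CH2Cl2, 0 °C → rt; aq. Na2S2O3/NaHCO3 wash; then Et3N (cat.), MeOH, rt
Reagents that add atoms: 3-chloroperbenzoic acid, O=C(OO)c1cccc(Cl)c1
Why: Dakin-type Baeyer–Villiger oxidation, in which the ortho-alkoxy donor favours aryl migration to the formate; amine-catalysed methanolysis of the formate is mild enough to leave the aryl silyl ether and the MOM acetal intact.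

Step 5
Reactants: 8 2-(methoxymethoxy)-5-{[tri(propan-2-yl)silyl]oxy}phenol; 9 trichloroethylene
Product: 11 {3-{[(E)-1,2-dichloroethenyl]oxy}-4-(methoxymethoxy)phenoxy}tri(propan-2-yl)silane, via dichloroacetylene 10 (not isolated)
Conditions: K2CO3, DMF, 70 °C
Reagents that add atoms: none
Why: Base-mediated dehydrochlorination of trichloroethylene and trans addition of the phenol across the resulting chloroalkyne, the established preparation of aryl (E)-1,2-dichlorovinyl ethers; the hindered triisopropylsilyl ether should resist anhydrous carbonate.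

Step 6
Reactants: 11 {3-{[(E)-1,2-dichloroethenyl]oxy}-4-(methoxymethoxy)phenoxy}tri(propan-2-yl)silane
Product: 14 {3-(ethynyloxy)-4-(methoxymethoxy)phenoxy}tri(propan-2-yl)silane, via chloroethynyl ether 12 (not isolated), via lithium acetylide 13 (not isolated)
Conditions: n-BuLi (2.2 equiv), THF, −78 → −40 °C; then sat. aq. NH4Cl, −78 °C; used promptly, kept cold in solution
Reagents that add atoms: none
Why: Dehydrochlorination to the chloroalkyne, lithium–chlorine exchange and protonation, the standard route from dichlorovinyl ethers to terminal aryl ynol ethers; the low temperature keeps MOM-directed ortho-lithiation and attack at silicon out of the way.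

Step 7
Reactants: 3 3,5-dibromo-2H-pyran-2-one; 14 {3-(ethynyloxy)-4-(methoxymethoxy)phenoxy}tri(propan-2-yl)silane
Product: 16 {3-(2,4-dibromophenoxy)-4-(methoxymethoxy)phenoxy}tri(propan-2-yl)silane, via bicyclic lactone 15 (not isolated)
Conditions: 3 (2 equiv), PhMe, BHT (cat.), 105 °C, sealed tube, slow addition of 14
Reagents that add atoms: none
Why: Proposed new method: the electron-rich ynol ether should add as the 2π partner across C3 and C6 of the electron-poor pyrone diene in a thermal [4+2] cycloaddition, and the 2-oxabicyclo[2.2.2]octa-5,7-dien-3-one 15 should then lose CO2 by retro-[4+2] and be aromatic at once because the dienophile is an alkyne. The closest known reaction types are the Diels–Alder additions of 3,5-dibromo-2-pyrone to enol ethers and the pyrone–alkyne cycloaddition with CO2 extrusion to benzenes; an aryl ynol ether has not been shown as the partner. The one ring closed is the new benzene ring, formed intermolecularly from pyrone C3–C6 and the two alkyne carbons through two C–C bonds (alkyne CH to C6, alkyne C–O to C3). No stereocentre remains in the product, since the bridgeheads of 15 are lost on aromatisation. The step needs regioselectivity only, which the polarisation of both partners should secure: the nucleophilic terminal carbon of the ynol ether bonds to the electrophilic C6, the same orientation that puts the donor at C5 of the enol-ether adducts of this pyrone, whereas the opposite orientation would give the 3,5-dibromophenyl ether. The aryl ynol ether has no β-hydrogen for ketene-forming elimination, and slow addition into excess pyrone with BHT should limit its polymerisation.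

Step 8
Reactants: 16 {3-(2,4-dibromophenoxy)-4-(methoxymethoxy)phenoxy}tri(propan-2-yl)silane
Product: 17 3-(2,4-dibromophenoxy)-4-(methoxymethoxy)phenol
Conditions: TBAF, AcOH, THF, 0 °C → rt
Reagents that add atoms: none
Why: Fluoride-mediated cleavage of the aryl silyl ether; the MOM acetal, the diaryl ether and the aryl bromides are inert to buffered fluoride.

Step 9
Reactants: 17 3-(2,4-dibromophenoxy)-4-(methoxymethoxy)phenol
Product: 18 2,6-dibromo-3-(2,4-dibromophenoxy)-4-(methoxymethoxy)phenol
Conditions: NBS (2.05 equiv), iPr2NH (cat.), CH2Cl2, 0 °C, dark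
Reagents that add atoms: N-bromosuccinimide, O=C1CCC(=O)N1Br
Why: Amine-catalysed ortho-selective electrophilic bromination of a phenol; the para position is blocked by the MOM ether, both ortho positions are further activated by the aryloxy group (one ortho, one para to it), the dibromophenyl ring is deactivated, and the acid-free conditions spare the MOM group.

Step 10
Reactants: 18 2,6-dibromo-3-(2,4-dibromophenoxy)-4-(methoxymethoxy)phenol
Product: 19 1,3-dibromo-4-(2,4-dibromophenoxy)-2-methoxy-5-(methoxymethoxy)benzene
Conditions: MeI, K2CO3, acetone, 50 °C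
Reagents that add atoms: iodomethane, CI
Why: Williamson O-methylation; the 2,6-dibromophenol is acidic and its phenoxide, though flanked, is readily alkylated by the small electrophile.

Step 11
Reactants: 19 1,3-dibromo-4-(2,4-dibromophenoxy)-2-methoxy-5-(methoxymethoxy)benzene
Product: 20 3,5-dibromo-2-(2,4-dibromophenoxy)-4-methoxyphenol
Conditions: conc. HCl (cat.), MeOH, 50 °C
Reagents that add atoms: none
Why: Acid-catalysed acetal exchange removes the MOM group as dimethoxymethane; the aryl methyl ether, the diaryl ether and the aryl bromides do not react under these conditions.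

## Compound list

1 | coumalic acid (2-oxo-2H-pyran-5-carboxylic acid) | O=C(O)C1=COC(=O)C=C1 | starting material
2 | 5-bromo-2H-pyran-2-one | O=C1C=CC(Br)=CO1 | intermediate
3 | 3,5-dibromo-2H-pyran-2-one | O=C1OC=C(Br)C=C1Br | intermediate
4 | 2,5-dihydroxybenzaldehyde | O=Cc1cc(O)ccc1O | starting material
5 | 2-hydroxy-5-{[tri(propan-2-yl)silyl]oxy}benzaldehyde | O=Cc1cc(O[Si](C(C)C)(C(C)C)C(C)C)ccc1O | intermediate
6 | 2-(methoxymethoxy)-5-{[tri(propan-2-yl)silyl]oxy}benzaldehyde | COCOc1ccc(O[Si](C(C)C)(C(C)C)C(C)C)cc1C=O | intermediate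
7 | 2-(methoxymethoxy)-5-{[tri(propan-2-yl)silyl]oxy}phenyl formate | COCOc1ccc(O[Si](C(C)C)(C(C)C)C(C)C)cc1OC=O | intermediate
8 | 2-(methoxymethoxy)-5-{[tri(propan-2-yl)silyl]oxy}phenol | COCOc1ccc(O[Si](C(C)C)(C(C)C)C(C)C)cc1O | intermediate
9 | trichloroethylene | ClC=C(Cl)Cl | starting material
10 | dichloroacetylene | ClC#CCl | intermediate
11 | {3-{[(E)-1,2-dichloroethenyl]oxy}-4-(methoxymethoxy)phenoxy}tri(propan-2-yl)silane | COCOc1ccc(O[Si](C(C)C)(C(C)C)C(C)C)cc1O/C(Cl)=C\Cl | intermediate
12 | {3-[(chloroethynyl)oxy]-4-(methoxymethoxy)phenoxy}tri(propan-2-yl)silane | COCOc1ccc(O[Si](C(C)C)(C(C)C)C(C)C)cc1OC#CCl | intermediate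
13 | lithium 2-{2-(methoxymethoxy)-5-{[tri(propan-2-yl)silyl]oxy}phenoxy}ethynide | COCOc1ccc(O[Si](C(C)C)(C(C)C)C(C)C)cc1OC#C[Li] | intermediate
14 | {3-(ethynyloxy)-4-(methoxymethoxy)phenoxy}tri(propan-2-yl)silane | COCOc1ccc(O[Si](C(C)C)(C(C)C)C(C)C)cc1OC#C | intermediate
15 | 4,7-dibromo-5-{2-(methoxymethoxy)-5-{[tri(propan-2-yl)silyl]oxy}phenoxy}-2-oxabicyclo[2.2.2]octa-5,7-dien-3-one (racemic, transient) | O=C1OC2C=C(Oc3cc(O[Si](C(C)C)(C(C)C)C(C)C)ccc3OCOC)C1(Br)C=C2Br | intermediate
16 | {3-(2,4-dibromophenoxy)-4-(methoxymethoxy)phenoxy}tri(propan-2-yl)silane | COCOc1ccc(O[Si](C(C)C)(C(C)C)C(C)C)cc1Oc1ccc(Br)cc1Br | intermediate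
17 | 3-(2,4-dibromophenoxy)-4-(methoxymethoxy)phenol | COCOc1ccc(O)cc1Oc1ccc(Br)cc1Br | intermediate
18 | 2,6-dibromo-3-(2,4-dibromophenoxy)-4-(methoxymethoxy)phenol | COCOc1cc(Br)c(O)c(Br)c1Oc1ccc(Br)cc1Br | intermediate
19 | 1,3-dibromo-4-(2,4-dibromophenoxy)-2-methoxy-5-(methoxymethoxy)benzene | COCOc1cc(Br)c(OC)c(Br)c1Oc1ccc(Br)cc1Br | intermediate
20 | 3,5-dibromo-2-(2,4-dibromophenoxy)-4-methoxyphenol | COc1c(Br)cc(O)c(Oc2ccc(Br)cc2Br)c1Br | target

## Step count and risk

Total step count: 11. Longest linear sequence: 10 steps (steps 2–11, from 2,5-dihydroxybenzaldehyde); step 1 is the one-step branch to the pyrone.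

Steps most likely to fail:

1. Step 7 (proposed new method). The ynol ether may polymerise or be hydrated faster than it adds to the pyrone, or the two partners may add in both orientations. Fallback, from phenol 8 back to diaryl ether 16: the ether bond would be made by metal-free O-arylation with a diaryliodonium salt. 1,3-Dibromobenzene is treated with I2, mCPBA and TfOH in CH2Cl2; iodination para to one bromine and ortho to the other should give bis(2,4-dibromophenyl)iodonium trifluoromethanesulfonate F1. The potassium phenoxide of 8 (t-BuOK, THF, 0 °C → rt) is then arylated by F1 to give 16, and the route continues at step 8.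

2. Step 5. Silyl transfer to the phenoxide or loss of the silyl ether in hot carbonate/DMF, or incomplete capture of the volatile chloroalkyne, would erode the dichlorovinyl ether. Fallback, from aldehyde 6 back to ynol ether 14: the two-carbon unit would be built on the formate carbon. Aldehyde 6 is oxidised with mCPBA as in step 4, but formate 7 is isolated without methanolysis. Dichloromethylenation with PPh3/CCl4 (THF, 60 °C), a Wittig-type olefination known for formate esters, should give {3-[(2,2-dichloroethenyl)oxy]-4-(methoxymethoxy)phenoxy}tri(propan-2-yl)silane F2. n-BuLi (2.2 equiv, THF, −78 °C) then removes the vinylic hydrogen next to oxygen and expels chloride to reach the same chloroethynyl ether 12, which goes on through 13 to 14 after the NH4Cl quench.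

3. Step 9. The phenol para to the acetal oxygen may be oxidised towards a quinone with loss of the MOM group, or the second bromine may enter next to the MOM ether and not at the crowded position between OH and OAr. Fallback, from diaryl ether 16 to target 20: the acetal is exchanged for an electron-withdrawing acetate before bromination.
   - HCl (cat.) in MeOH removes the MOM group from 16 to give 2-(2,4-dibromophenoxy)-4-{[tri(propan-2-yl)silyl]oxy}phenol F3.
   - Ac2O/pyridine gives 2-(2,4-dibromophenoxy)-4-{[tri(propan-2-yl)silyl]oxy}phenyl acetate F4.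
   - HF·pyridine in THF frees 2-(2,4-dibromophenoxy)-4-hydroxyphenyl acetate F5.
   - Br2 (2.1 equiv) with NaOAc in AcOH should brominate both positions ortho to the phenol, now the only strong director, to give 3,5-dibromo-2-(2,4-dibromophenoxy)-4-hydroxyphenyl acetate F6.
   - MeI/K2CO3 in acetone at rt gives 3,5-dibromo-2-(2,4-dibromophenoxy)-4-methoxyphenyl acetate F7.
   - K2CO3 in MeOH removes the acetate to give 20.

Further compounds
F1 | step 7 | bis(2,4-dibromophenyl)iodonium trifluoromethanesulfonate | Brc1ccc([I+]c2ccc(Br)cc2Br)c(Br)c1.[O-]S(=O)(=O)C(F)(F)F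
F2 | step 5 | {3-[(2,2-dichloroethenyl)oxy]-4-(methoxymethoxy)phenoxy}tri(propan-2-yl)silane | COCOc1ccc(O[Si](C(C)C)(C(C)C)C(C)C)cc1OC=C(Cl)Cl
F3 | step 9 | 2-(2,4-dibromophenoxy)-4-{[tri(propan-2-yl)silyl]oxy}phenol | Oc1ccc(O[Si](C(C)C)(C(C)C)C(C)C)cc1Oc1ccc(Br)cc1Br
F4 | step 9 | 2-(2,4-dibromophenoxy)-4-{[tri(propan-2-yl)silyl]oxy}phenyl acetate | CC(=O)Oc1ccc(O[Si](C(C)C)(C(C)C)C(C)C)cc1Oc1ccc(Br)cc1Br
F5 | step 9 | 2-(2,4-dibromophenoxy)-4-hydroxyphenyl acetate | CC(=O)Oc1ccc(O)cc1Oc1ccc(Br)cc1Br
F6 | step 9 | 3,5-dibromo-2-(2,4-dibromophenoxy)-4-hydroxyphenyl acetate | CC(=O)Oc1cc(Br)c(O)c(Br)c1Oc1ccc(Br)cc1Br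
F7 | step 9 | 3,5-dibromo-2-(2,4-dibromophenoxy)-4-methoxyphenyl acetate | CC(=O)Oc1cc(Br)c(OC)c(Br)c1Oc1ccc(Br)cc1Br
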